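The numbers in the tables were generated by integration on assumed constants; noise was put on by code.

- A leftover opens this reckoning: the D still in the flask once the E charged has reacted.

| flask | D | E | remark | time |
|---|---|---|---|---|
| teal | 6 mM | 24 mM | run made earlier |  |
| noon | 6.0 mM | 36.0 mM |  | 25 min |
| dusk | 12 mM | 36.0 mM |  | 25 min |
| midnight | 25 mM | 36.0 mM |  | 25 min |
| summer | 50 mM | 36.0 mM |  | 25 min |
| winter | 100 mM | 36.0 mM |  | 25 min |

teal run (percent of the D charged)

| time / min | G / % | Z / % |
|---|---|---|
| 0.667 | 0 | 0 |
| 1.50 | 0 | 1 |
| 4.00 | 7 | 4 |
| 8.00 | 20 | 18 |

(readings scatter by 2 percentage points)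

- solid, in amounts per volume of the solution: E
- at the start none of E is in solution
- "hardly changes" means that all values lie within two and a half points (for a concentration: within two and a half percent of the largest)

- [G] at the end for noon, dusk, midnight, summer, winter, in this order
- how that number moves from the first to the last of them (falls all the way / rises all the way / falls, then rises / rises, then falls / hardly changes)

- Two amounts stand against each other, c_D and c_E as charged. In the teal run, G and Z together reach 2.28 mM at 8.00 min, less than the 24 mM of E charged. Those readings therefore do not show how many E one D takes, so one E per D is an assumption of this reckoning.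
- Winter then has a leftover share of 64.0%, the part of the charged D that stays once each E has taken one D, which is one minus c_E/c_D. Summer has 28.0%, and E is the limiting reagent in both.
- In midnight, c_D lies below c_E, so the share there is nil.
- This reckoning also takes G → Z to run without E. G is then fed while unreacted E remains and drains afterwards, so c_G should rise with c_D and fall again once c_D passes c_E.
- The forecast differs: 0.03 mM, 0.2 mM, 3.5 mM, 10 mM, 17 mM, so rises all the way, on the ground "I assume D + E → G and then G + E → Z".
- The flasks give 0.460 mM, 0.970 mM, 2.18 mM, 2.42 mM, 0.813 mM, so rises, then falls, turning at 39 mM of D.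

    D + J → G (k = 0.110 L mol⁻¹ s⁻¹)
    E ⇌ J, rate k2*(cs2 - [J]) while solid is left; crystals form when [J] > cs2 (solubility = 18.0 mM, k = 0.00420 s⁻¹)
    Z ⇌ L (K = 0.390, k = 9.40 × 10⁻⁵ s⁻¹)
    G → Z (k = 0.00400 s⁻¹)

- In noon, the half-life of G by its turning into Z, 2.9 min at 3.88 min, is short against the 25 min, while G is then made 2.31 times as fast as it is used up. Winter has E at 0% of its charge by 12.5 min, and at the end G at 0.813% and D at 64.0% of the D charged, level with its leftover share of 64.0%. Summer holds D at 33.1% at the end and 28.0% at 250 min, level with its share of 28.0%.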